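The rate constants of the two D + L steps, together with the charge of Z, divide each D that reacts between E and D.L, and you should carry that division through this flask.

    L + E → L.E (k1 = 0.0031 M⁻¹ s⁻¹)
    X ⇌ L, rate k2*(csat - [L]) (k2 = 0.0012 s⁻¹, csat = 9.9 mM)
    D + L + Z → Z + E (k3 = 22 M⁻² s⁻¹)
    D + L → D.L (k4 = 0.020 M⁻¹ s⁻¹)
    J ⇌ E, rate k5*(cs5 - [E]) while solid is left; crystals form when [E] > cs5 (cs5 = 4.5 mM, k5 = 0.0018 s⁻¹)

D 0.10 M; X 9.9 mM (held); Z 0.26 mM; time 1.5 h

- for E the J are counted in
- as a solid, counted per litre of solution: J
- at the start none of L is dissolved
- run time (flask): 1.5 h

- how much E and J together there is at 1.5 h, in percent of the D charged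
- concentration of L in solution at 1.5 h, in percent of saturation

Z comes back unchanged and both routes go with D times L, so their ratio stays constant, and the plain route at 0.020 M⁻¹ s⁻¹ outruns the catalysed one at 0.00572 M⁻¹ s⁻¹. The share of lost D that becomes E, the selectivity, is 22.2%. Since J counts with E, y is this share of the D lost, less what L takes from E.

From above, the gas transfer delivers at most 64.2% of the charge, which caps y at 14.3%. To tighten this, note that L stays above the level where transfer balances use by the full charge of D, 31.8% of saturation, once its first climb is over. Allowing for that climb and for the L still dissolved, D lost is at most 41.6%, so y is at most 9.25%.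

From below, that much loss still holds L under 44.4% of saturation, so D lost is at least 31.3%. Taking off at most 0.681% for L.E, on both E and L, y is at least 6.12%.

The forecast gives y as 8.1% (7.8% to 8.5%) and sat as 42% (40% to 44%), reasoning that “22% of the D consumed becomes E”. Its y range lies inside your bracket.

The flask gives y as 8.17% and sat as 41.7%. At 1.50 h the plain route uses L 3.5 times as fast as the catalysed one. Doubling the catalysed constant brings y to 14.4%, above the forecast's range. In the neighbour charged with 1.0 × 10⁻⁴ M of Z, the share becomes 9.91%, which on its 35.7% of D lost gives 3.54%. The computed y there is 3.43%, with 0.115% as L.E.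

The constants used here were chosen freely; the run is a simulation.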